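In a one-step world you would read the product from one rate constant and the clock, but here J.L forms from J and L, L has first to come out of Z, and J leaks to G and Q.

    Z ⇌ L + D (K1 = 6.7 × 10⁻⁴ M, k1 = 0.093 /min)
    J ⇌ G (K2 = 0.13, k2 = 0.63 /min)
    J → Q (k3 = 0.0052 /min)
    J + L ⇌ J.L (K4 = 2.9 /M, k4 = 360 /M/min)

| setting | birch | oak | ash | maple | alder |
|---|---|---|---|---|---|
| Z | 0.60 mM | 1.5 mM | 5.0 mM | 15 mM | 50 mM |
| J | 5.00 equiv | 5.00 equiv | 5.00 equiv | 5.00 equiv | 5.00 equiv |
| time | 20 min | 20 min | 20 min | 20 min | 20 min |

- [J.L] at the end for birch, oak, ash, maple, alder, in this order
- the shape of the row from first to last (hardly changes / falls, then rises / rises all the way / rises, then falls / falls all the way)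

- "hardly changes" means that all values lie within two and a half points (for a concentration: within two and a half percent of the largest)
- run time (birch): 20 min

Start by freezing J. J and G relax to their balance with a half-life of 0.127 min, far shorter than the 20 min run, so you can take a fraction 88.5 % of the J pool as free J and the rest as G. Step 3 is slower: its half-life by itself, 130 min, is longer than the run. It draws on free J, so the pool shrinks at 0.00460 /min. Together these give the free-J fraction f, the part of J's own charge standing free at the end: 80.7 %. Steps 2 and 3 each have one species on the left, so the charge cancels from f, and I use the same f from birch to alder.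

Now step 4. It runs back at 124 /min, a half-life of 0.00559 min against the run, so J.L stands in pre-equilibrium with J and L. The ratio of J.L to L is then K4 times free J. Call this the capture ratio w: K4 times f times 5.00 times the Z charged. It is 0.00702 for birch, 0.0176 for oak, 0.0585 for ash, 0.176 for maple and 0.585 for alder.

Step 1 has a forward half-life of 7.5 min, the way back not counted, which is shorter than the run, so I take it at equilibrium. Let u be the fraction of Z that has dissociated. The square of u over the Z fraction left then equals (1 + w) times K1 over the Z charged, and J.L holds the share w/(1 + w) of u. Solving this gives my row: 0.00267 mM, 0.0125 mM, 0.0863 mM, 0.458 mM and 2.50 mM. It rises from first to last, and even as a fraction of Z it grows from 0.445 % to 5.00 %. At alder, J.L takes 1.00 % of J's charge, much less than f.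

The forecast reads 0.0026 mM, 0.0125 mM, 0.086 mM, 0.455 mM and 2.48 mM, a row that rises all the way, on the ground that “both J and L grow with loading”, and at birch it stands below my figure.

The flask gives 0.00260 mM, 0.0125 mM, 0.0860 mM, 0.455 mM and 2.48 mM: the row rises all the way. Birch's Z stands at 37.8 % of its charge after 20.0 min and at 36.3 % after 200 min. With f, maple's capture ratio comes to 0.176, and after 20.0 min maple holds J.L at 3.04 % beside L at 17.4 % of the Z charged, a ratio of 0.175.

The numbers were chosen freely; no experiment stands behind them.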